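## Structural features

The target is a single benzene ring (ring A) with four substituents in a 1,2,4,5 arrangement. C1 carries a 3-(benzoyloxy)prop-1-en-2-yl group (C8 on the ring, C9 the terminal methylene, C10 the CH2 bearing the benzoate), C3 a free hydroxyl, C4 a methyl and C6 an isobutyrate, while C2 and C5 carry hydrogen. The two oxygens are para, so the core is a methylhydroquinone acylated on one oxygen only, the one next to the branched side chain. There is no stereocentre and no stereogenic double bond; the only alkene is the 1,1-disubstituted C8=C9. The fragile groups are the aryl isobutyrate (cleaved or moved by bases and nucleophiles), the allylic benzoate (ionized by zerovalent palladium or acid, cleaved by base) and the aryl-substituted alkene (acid, radical polymerization); loss of the aryl ester would expose a hydroquinone that oxidizes to the quinone. The real difficulty is telling apart two phenol oxygens of almost equal electronic character and putting the acyl group on the more hindered one. The key step uses the para-dioxygen pattern of ring A: the C3 oxygen maps onto the carbonyl of a cyclobutenone and the C6 oxygen onto an acylated tertiary carbinol carbon, C1 and C2 onto the ring alkene, and C5, C4 and the methyl onto a propenyl group. The C3–C4 bond is therefore the bond to make, and the oxygens are differentiated before the arene exists.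

## Logic of the disconnections

18 to 15. The C3–C4 bond of ring A is cut and the bond between the carbons that become C3 and C6 is restored, which turns the arene into the isomeric four-membered ring of 15 (through 17 and 16). The cut is made here because the free C3 hydroxyl and the C6 ester then correspond to a ketone and an acylated tertiary alkoxide, two oxygens that are different from the start. The gain is that 15 is assembled from three small pieces and no phenol is ever protected or selected. The demand is a ring opening that turns the acyloxy group outward and the propenyl group toward the ketene, at a temperature that the two esters and the alkene tolerate.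

15 to 13 to 12. The benzoyl–oxygen bond at C10 is cut and the hydroxyl is then masked as a silyl ether. A benzoate cannot pass through the organolithium steps, a bulky silyl ether can. The gain is an inert C10 oxygen through steps 2 to 4. The demand is that silyl removal and benzoylation leave the tertiary, doubly allylic isobutyrate and the strained enone untouched, and that the silyl group resists the acid of step 3.

12 to 7, 8 and 9. The bond between the quaternary ring carbon and the propenyl carbon and the oxygen–acyl bond of the isobutyrate are cut. Both are made in one flask, by addition of 10 (from 8) to a carbonyl and trapping of alkoxide 11 with 9. The gain is that the quaternary carbon becomes one carbonyl of 7. The demand is addition at the carbonyl next to the alkenyl-bearing carbon, a single addition, retention of the E geometry and acylation of a hindered alkoxide.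

7 to 5 to 3 and 2. The bond between the ring carbon and C8 is cut, and the ring C–H and the two carbonyls are traced back, through 6, to the dialkoxy enone pattern of 5. All four ring carbons then come from 3 and the side chain from 4 (made from 2). The demand is mono-addition to 3, hydride delivery to the one remaining carbonyl, and an acid hydrolysis that turns both carbinol carbons into the ring alkene without harming the silyl ether or the exocyclic alkene.

2 to 1. The oxygen–silicon bond is cut. The demand is a silyl group bulky enough not to migrate from oxygen to carbon after lithiation and stable to the acid of step 3.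

## Other disconnections considered

Alternative 1: The C1–C8 bond and the C10–O bond are cut. In the forward sense aryl iodide A2 (4-(tert-butyldimethylsilyloxy)-2-iodo-5-methylphenyl 2-methylpropanoate), propadiene A3 and cesium benzoate A4 would be joined under a zerovalent palladium catalyst: oxidative addition, insertion of A3 with the aryl group on its central carbon, and attack of benzoate on the resulting allyl complex of divalent palladium. This gives A1 (2-[5-(tert-butyldimethylsilyloxy)-2-(isobutyryloxy)-4-methylphenyl]prop-2-en-1-yl benzoate), and fluoride would then free the C3 hydroxyl.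
- In its favour: the whole side chain is attached in one catalytic operation to an intact arene, and the plan is more convergent than the chosen one; on convergence it is the better.
- Against it: A2 has to be made from 2-methylbenzene-1,4-diol A5 with the two oxygens told apart by reagent selectivity. Its iodine must sit ortho to the acyloxy group, whereas electrophilic iodination is directed ortho to the stronger silyloxy donor. Carboxylates are modest nucleophiles for allylpalladium intermediates, and the allylic benzoate of A1 can re-ionize under the same catalyst. A4 is basic enough to threaten the aryl ester, and A3 is a gas to be dosed.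
- Comparison: on structure, the chosen plan creates the oxygen differentiation in the ring-forming event, while this one must prepare it beforehand. On mechanism, a three-component catalytic cascade with several chemoselectivity questions stands against a unimolecular thermal sequence with one selectivity element. On step economy the two are about equal (roughly four steps to A2, then two), with one step after the key step here and none in the chosen plan.

Alternative 2: The C2–C3, C1–C6 and C5–C6 bonds are cut. Carbene complex A7 (pentacarbonyl[(4-methoxybenzyloxy)(prop-1-en-2-yl)methylidene]chromium, a zerovalent chromium species), the terminal alkyne of A8 (2-methylidenebut-3-yn-1-yl benzoate) and one CO ligand would combine on mild heating (Dötz benzannulation). After mild oxidative removal of the metal this gives A6 (2-[2-hydroxy-5-(4-methoxybenzyloxy)-4-methylphenyl]prop-2-en-1-yl benzoate). Acylation of the C6 hydroxyl with 9 and removal of the 4-methoxybenzyl group would finish the synthesis.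
- In its favour: ring A is built with the oxygens already different and the free hydroxyl is the one to be acylated; on this point it is the equal of the chosen plan. The regiochemistry with a terminal alkyne is dependable. Two fragments of similar size give a shorter longest linear sequence, where it is the better.
- Against it: chromium is used in stoichiometric amount. A7 needs O-alkylation of an acylchromate with a 4-methoxybenzyl electrophile, which is less routine than methylation. The conjugated alkene of A8 can divert the carbene. Two steps follow the key step, and the last one removes a 4-methoxybenzyl ether from an electron-rich arene that carries an acid-sensitive alkene and an oxidation-sensitive hydroquinone monoester.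
- Comparison: on structure both plans construct ring A with differentiated oxygens. On mechanism both end in a six-electron closure of a dienylketene, metal-bound here and free in the chosen plan. On step economy the count is similar, the linear sequence shorter here, but with two steps after the key step and stoichiometric metal waste.

Alternative 3: The C3–C2 and C6–C1 bonds are cut. 4-Methylfuran-2-yl 2-methylpropanoate A10 and the ynone A11 (2-oxobut-3-yn-1-yl benzoate) would undergo a [4+2] cycloaddition to the oxanorbornadiene A12 ((±)-2-[2-(benzoyloxy)acetyl]-5-methyl-7-oxabicyclo[2.2.1]hepta-2,5-dien-1-yl 2-methylpropanoate). Its bridge would open in the same pot to A9 (2-[2-(benzoyloxy)acetyl]-4-hydroxy-5-methylphenyl 2-methylpropanoate). Methylenation of the ketone would then supply C9.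
- In its favour: it is the shortest plan, it is metal-free in the key step (equal), and ring formation and oxygen differentiation occur together (equal). The regiochemistry is the electronically matched one, the unsubstituted furan terminus bonding to the alkyne CH.
- Against it: an acyloxyfuran is a weaker and more labile diene than a silyloxy- or alkoxyfuran. The bridge of A12 must break at the acyloxy-bearing carbon, since the other mode loses the isobutyrate. The ketone of A9, flanked by an aryl ester, an α-benzoyloxy methylene and a free phenol, must then be methylenated: a basic ylide would deprotonate the phenol and invite acyl migration or loss of benzoate, and titanium-based methylenation reagents distinguish ketone from ester only imperfectly.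
- Comparison: on structure this plan forms ring A without C9 and leaves a difficult C=C construction for the end, whereas the chosen plan carries the complete side chain into the ring-forming step. On mechanism a bimolecular cycloaddition plus ionic bridge opening stands against a unimolecular electrocyclic sequence. On step count this alternative is the better (about five steps); on the safety of the last step the chosen plan is the better.

Key step: step 7

Remark: the target is achiral; 5, 11 to 15 and 17 are formed as racemates and 6 as a mixture of diastereomers, all of these centres being destroyed later; commercial 8 is taken to be the pure E isomer.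

## Route

Step 1
Reactants: 1 2-bromoprop-2-en-1-ol
Product: 2 [(2-bromoprop-2-en-1-yl)oxy](tert-butyl)diphenylsilane
Conditions: tert-butyl(chloro)diphenylsilane, imidazole, CH2Cl2, 0 °C → rt
Reagents that add atoms: tert-butyl(chloro)diphenylsilane, CC(C)(C)[Si](Cl)(c1ccccc1)c1ccccc1
Why: Imidazole-promoted O-silylation of a primary alcohol; the tert-butyldiphenylsilyl group is chosen because it resists the acid of step 3, is too bulky to migrate from oxygen to the lithiated carbon in step 2 and is still cleaved by fluoride.

Step 2
Reactants: 2 [(2-bromoprop-2-en-1-yl)oxy](tert-butyl)diphenylsilane; 3 diisopropyl squarate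
Product: 5 (±)-4-hydroxy-2,3-diisopropoxy-4-[3-(tert-butyldiphenylsilyloxy)prop-1-en-2-yl]cyclobut-2-en-1-one, via alkenyllithium 4 (not isolated)
Conditions: 2, tert-butyllithium (2.05 equiv), Et2O, −78 °C; then 3, THF, −78 °C; aq. NH4Cl
Reagents that add atoms: none
Why: Bromine–lithium exchange at −78 °C gives 4, which adds 1,2 to one carbonyl of the squarate ester; the alkoxide formed deactivates the second carbonyl, so a single addition is expected, and the new carbinol centre is racemic and is removed in step 3.

Step 3
Reactants: 5 (±)-4-hydroxy-2,3-diisopropoxy-4-[3-(tert-butyldiphenylsilyloxy)prop-1-en-2-yl]cyclobut-2-en-1-one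
Product: 7 3-[3-(tert-butyldiphenylsilyloxy)prop-1-en-2-yl]cyclobut-3-ene-1,2-dione, via cyclobutenediol 6 (not isolated)
Conditions: LiAlH4, THF, −78 → −20 °C; aq. potassium sodium tartrate; crude 6, 12 M HCl (3 equiv), CH2Cl2, 0 °C → rt
Reagents that add atoms: water, O
Why: Hydride adds 1,2 to the remaining vinylogous-ester carbonyl; acid then ionizes each carbinol in turn to an alkoxy-stabilized allyl cation that takes up water at the alkoxy carbon and loses isopropanol (two Stork–Danheiser-type transpositions), so the two carbinol carbons become the ring alkene (C–H next to C–alkenyl) and the two alkoxy carbons the carbonyls; the silyl ether should survive the short acid exposure.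

Step 4
Reactants: 7 3-[3-(tert-butyldiphenylsilyloxy)prop-1-en-2-yl]cyclobut-3-ene-1,2-dione; 8 (E)-1-bromoprop-1-ene; 9 isobutyryl chloride
Product: 12 (±)-4-(isobutyryloxy)-4-[(E)-prop-1-enyl]-3-[3-(tert-butyldiphenylsilyloxy)prop-1-en-2-yl]cyclobut-2-en-1-one, via (E)-prop-1-enyllithium 10 (not isolated), via lithium alkoxide 11 (not isolated)
Conditions: 8, tert-butyllithium (2.0 equiv), Et2O, −78 °C; add to 7, THF, −78 °C; then 9, −78 → 0 °C
Reagents that add atoms: isobutyryl chloride (9), CC(C)C(=O)Cl
Why: Bromine–lithium exchange proceeds with retention of the E geometry; 10 should add 1,2 to the carbonyl next to the alkenyl-bearing carbon, because the other carbonyl is the β-substituted (vinylogous) one and is deactivated by donation from the alkenyl group; the tertiary lithium alkoxide 11 is O-acylated in the same flask, and the quaternary centre is racemic and disappears in step 7.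

Step 5
Reactants: 12 (±)-4-(isobutyryloxy)-4-[(E)-prop-1-enyl]-3-[3-(tert-butyldiphenylsilyloxy)prop-1-en-2-yl]cyclobut-2-en-1-one
Product: 13 (±)-4-(isobutyryloxy)-4-[(E)-prop-1-enyl]-3-(3-hydroxyprop-1-en-2-yl)cyclobut-2-en-1-one
Conditions: Bu4NF, AcOH (1:1), THF, 0 °C → rt
Reagents that add atoms: none
Why: Fluoride cleaves the silicon–oxygen bond; buffering with acetic acid keeps the liberated primary oxygen protonated, so that neither acyl migration from the tertiary ester nor base-induced opening of the cyclobutenone is expected.

Step 6
Reactants: 13 (±)-4-(isobutyryloxy)-4-[(E)-prop-1-enyl]-3-(3-hydroxyprop-1-en-2-yl)cyclobut-2-en-1-one; 14 benzoyl chloride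
Product: 15 (±)-4-(isobutyryloxy)-4-[(E)-prop-1-enyl]-3-[3-(benzoyloxy)prop-1-en-2-yl]cyclobut-2-en-1-one
Conditions: 14, pyridine, DMAP (cat.), CH2Cl2, 0 °C
Reagents that add atoms: benzoyl chloride (14), O=C(Cl)c1ccccc1
Why: Standard acylation of the only free hydroxyl, a primary allylic alcohol; no phenol is present at this stage, so no selectivity between hydroxyl groups is required.

Step 7
Reactants: 15 (±)-4-(isobutyryloxy)-4-[(E)-prop-1-enyl]-3-[3-(benzoyloxy)prop-1-en-2-yl]cyclobut-2-en-1-one
Product: 18 2-[5-hydroxy-2-(isobutyryloxy)-4-methylphenyl]prop-2-en-1-yl benzoate (target), via dienylketene 16 (not isolated), via cyclohexadienone 17 (not isolated)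
Conditions: PhMe (0.02 M, degassed), 110 °C, Ar
Reagents that add atoms: none
Why: Thermal conrotatory four-electron opening cleaves the bond between the carbonyl carbon and the acyloxy-bearing quaternary carbon and gives dienylketene 16; the lone pair of the ester oxygen favours outward rotation of the isobutyryloxy group (torquoselectivity), which places the (E)-propenyl group cis to the ketene. A thermal disrotatory six-electron electrocyclization of 16 then joins the ketene carbon to the methyl-bearing propenyl terminus, forming the C3–C4 bond and closing the six-membered ring A as cyclohexa-2,4-dienone 17. Enolization of 17, driven by aromatization, gives 18 with the former ketene oxygen as the free C3 hydroxyl and the isobutyrate unchanged at C6. The closest known reaction type is the Moore ring expansion of 4-alkenyl-4-hydroxy-, 4-alkoxy- and 4-silyloxycyclobutenones to hydroquinone derivatives; the acyloxy substrate differs only in having a weaker donor on the quaternary carbon. No stereocentre is created that persists: the centre of 15 is lost on ring opening and that of 17 on enolization. The one selectivity needed is the sense of rotation, which the oxygen substituent secures; a ketene of the wrong geometry cannot cyclize and should return to 15 by ring closure, so material is funnelled through 16. The C8=C9 alkene of 16 lies trans to the propenyl group across the central double bond and cannot enter a competing triene cyclization, and high dilution in an aprotic solvent protects the ketene from intermolecular capture.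

## Compound list

1 | 2-bromoprop-2-en-1-ol | C=C(Br)CO | starting material
2 | [(2-bromoprop-2-en-1-yl)oxy](tert-butyl)diphenylsilane | C=C(Br)CO[Si](c1ccccc1)(c1ccccc1)C(C)(C)C | intermediate
3 | diisopropyl squarate (3,4-diisopropoxycyclobut-3-ene-1,2-dione) | CC(C)OC1=C(OC(C)C)C(=O)C1=O | starting material
4 | [3-(tert-butyldiphenylsilyloxy)prop-1-en-2-yl]lithium | [Li]C(=C)CO[Si](c1ccccc1)(c1ccccc1)C(C)(C)C | intermediate (not isolated)
5 | (±)-4-hydroxy-2,3-diisopropoxy-4-[3-(tert-butyldiphenylsilyloxy)prop-1-en-2-yl]cyclobut-2-en-1-one | CC(C)OC1=C(OC(C)C)C(O)(C(=C)CO[Si](c2ccccc2)(c2ccccc2)C(C)(C)C)C1=O | intermediate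
6 | 1-[3-(tert-butyldiphenylsilyloxy)prop-1-en-2-yl]-2,3-diisopropoxycyclobut-2-ene-1,4-diol (mixture of diastereomers) | CC(C)OC1=C(OC(C)C)C(O)(C(=C)CO[Si](c2ccccc2)(c2ccccc2)C(C)(C)C)C1O | intermediate (not isolated)
7 | 3-[3-(tert-butyldiphenylsilyloxy)prop-1-en-2-yl]cyclobut-3-ene-1,2-dione | C=C(CO[Si](c1ccccc1)(c1ccccc1)C(C)(C)C)C1=CC(=O)C1=O | intermediate
8 | (E)-1-bromoprop-1-ene | C/C=C/Br | starting material
9 | isobutyryl chloride | CC(C)C(=O)Cl | starting material
10 | (E)-prop-1-enyllithium | C/C=C/[Li] | intermediate (not isolated)
11 | lithium (±)-4-oxo-1-[(E)-prop-1-enyl]-2-[3-(tert-butyldiphenylsilyloxy)prop-1-en-2-yl]cyclobut-2-en-1-olate | C/C=C/C1(O[Li])C(C(=C)CO[Si](c2ccccc2)(c2ccccc2)C(C)(C)C)=CC1=O | intermediate (not isolated)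
12 | (±)-4-(isobutyryloxy)-4-[(E)-prop-1-enyl]-3-[3-(tert-butyldiphenylsilyloxy)prop-1-en-2-yl]cyclobut-2-en-1-one | C/C=C/C1(OC(=O)C(C)C)C(C(=C)CO[Si](c2ccccc2)(c2ccccc2)C(C)(C)C)=CC1=O | intermediate
13 | (±)-4-(isobutyryloxy)-4-[(E)-prop-1-enyl]-3-(3-hydroxyprop-1-en-2-yl)cyclobut-2-en-1-one | C/C=C/C1(OC(=O)C(C)C)C(C(=C)CO)=CC1=O | intermediate
14 | benzoyl chloride | O=C(Cl)c1ccccc1 | starting material
15 | (±)-4-(isobutyryloxy)-4-[(E)-prop-1-enyl]-3-[3-(benzoyloxy)prop-1-en-2-yl]cyclobut-2-en-1-one | C/C=C/C1(OC(=O)C(C)C)C(C(=C)COC(=O)c2ccccc2)=CC1=O | intermediate
16 | (3Z,5E)-3-[3-(benzoyloxy)prop-1-en-2-yl]-4-(isobutyryloxy)hepta-1,3,5-trien-1-one (dienylketene) | O=C=C/C(C(=C)COC(=O)c1ccccc1)=C(OC(=O)C(C)C)\C=C\C | intermediate (not isolated)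
17 | (±)-3-[3-(benzoyloxy)prop-1-en-2-yl]-4-(isobutyryloxy)-6-methylcyclohexa-2,4-dien-1-one | CC1C=C(OC(=O)C(C)C)C(C(=C)COC(=O)c2ccccc2)=CC1=O | intermediate (not isolated)
18 | 2-[5-hydroxy-2-(isobutyryloxy)-4-methylphenyl]prop-2-en-1-yl benzoate | C=C(COC(=O)c1ccccc1)c1cc(O)c(C)cc1OC(=O)C(C)C | target

## Step count and risks

Total: 7 steps. Longest linear sequence: 7 steps (1 → 2 → 5 → 7 → 12 → 13 → 15 → 18).

Step 7 (key step). The most likely failure is a loss of torquoselectivity: an acyloxy group is a weaker donor than hydroxyl or alkoxyl, so part of the material may open with the ester turned inward. The ester carbonyl then lies next to the ketene and can capture it, or the substrate may simply need a temperature at which the esters and the alkene begin to suffer. The fallback sets out from 7 and returns at 18, using the hydroxy substrate, the best documented case of this ring expansion, and differentiating the phenols afterwards by size.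
- 7 is treated with 10 as in step 4, but alkoxide 11 is protonated with aqueous NH4Cl to give the tertiary alcohol (±)-4-hydroxy-4-[(E)-prop-1-enyl]-3-[3-(tert-butyldiphenylsilyloxy)prop-1-en-2-yl]cyclobut-2-en-1-one F1.
- Buffered fluoride gives the diol (±)-4-hydroxy-3-(3-hydroxyprop-1-en-2-yl)-4-[(E)-prop-1-enyl]cyclobut-2-en-1-one F2.
- The primary hydroxyl alone is benzoylated with 14 (pyridine, −20 °C) to (±)-4-hydroxy-4-[(E)-prop-1-enyl]-3-[3-(benzoyloxy)prop-1-en-2-yl]cyclobut-2-en-1-one F3.
- Thermolysis of F3 in toluene should give the hydroquinone 2-(2,5-dihydroxy-4-methylphenyl)prop-2-en-1-yl benzoate F4, which is kept under argon.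
- Chlorotriisopropylsilane with imidazole should silylate the C3 hydroxyl, flanked only by methyl, in preference to the C6 hydroxyl beside the branched side chain, giving 2-[2-hydroxy-4-methyl-5-(triisopropylsilyloxy)phenyl]prop-2-en-1-yl benzoate F5.
- Acylation of the remaining hydroxyl with 9 gives 2-[2-(isobutyryloxy)-4-methyl-5-(triisopropylsilyloxy)phenyl]prop-2-en-1-yl benzoate F6, and HF·pyridine then gives 18.

Step 4. The most likely failure is erosion of regioselectivity: the preferred carbonyl is also the more hindered one, so some addition at the carbonyl next to the ring C–H, or a second addition, may occur. Incomplete acylation of the hindered alkoxide is a lesser concern. The fallback sets out from 3 and returns at 12; it fixes the position of each group by the order of two additions instead of by a choice between two carbonyls.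
- 3 is reduced with LiAlH(OtBu)3 and hydrolysed with HCl to 3-isopropoxycyclobut-3-ene-1,2-dione F7.
- 10 adds to the carbonyl next to the alkoxy-bearing carbon, the established sense for alkoxycyclobutenediones, to give (±)-4-hydroxy-3-isopropoxy-4-[(E)-prop-1-enyl]cyclobut-2-en-1-one F8.
- The lithium alkoxide of F8 is treated with 4, which attacks the remaining vinylogous-ester carbonyl. Dilute acid then effects a Stork–Danheiser transposition with loss of isopropanol and gives the tertiary alcohol F1 described above.
- Deprotonation of F1 with LiN(SiMe3)2 at −78 °C regenerates 11, and acylation with 9 gives 12. This fallback also avoids 7 altogether.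

Step 3. The most likely failure is incomplete hydride delivery to a carbonyl that is both a vinylogous ester and flanked by an alkoxide. Unreduced 5 would then enter the acid step and end as the 4-isopropoxy dione. In addition, the second ionization, next to a carbonyl, needs strong acid, which the allylic silyl ether and the reactive C–H enedione must tolerate. The fallback sets out from 3 and returns at 7; it places the hydride step on the squarate ester itself, where it is established.
- 3 is reduced with LiAlH(OtBu)3 to (±)-4-hydroxy-2,3-diisopropoxycyclobut-2-en-1-one F9.
- Silylation with chlorotrimethylsilane and Et3N gives (±)-2,3-diisopropoxy-4-(trimethylsilyloxy)cyclobut-2-en-1-one F10.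
- 4 is added to the carbonyl of F10, and HCl in CH2Cl2 removes the trimethylsilyl group and both isopropoxy groups to give 7.

Step 5. The most likely failure is acyl migration from the tertiary oxygen to the liberated primary oxygen, or attack of the transient alkoxide on the strained enone, if buffering is imperfect. The fallback sets out from 7 and returns at 15; it moves the protecting-group exchange ahead of the sensitive ester.
- 7 is desilylated with HF·pyridine to 3-(3-hydroxyprop-1-en-2-yl)cyclobut-3-ene-1,2-dione F11.
- Benzoylation with 14 and 2,6-lutidine gives 2-(3,4-dioxocyclobut-1-en-1-yl)prop-2-en-1-yl benzoate F12.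
- Addition of 10 at −78 °C, where the strained enedione should react far faster than an alkyl benzoate, followed by 9, gives 15 directly.

## Further compounds

F1 | step 7 | (±)-4-hydroxy-4-[(E)-prop-1-enyl]-3-[3-(tert-butyldiphenylsilyloxy)prop-1-en-2-yl]cyclobut-2-en-1-one | C/C=C/C1(O)C(C(=C)CO[Si](c2ccccc2)(c2ccccc2)C(C)(C)C)=CC1=O
F2 | step 7 | (±)-4-hydroxy-3-(3-hydroxyprop-1-en-2-yl)-4-[(E)-prop-1-enyl]cyclobut-2-en-1-one | C/C=C/C1(O)C(C(=C)CO)=CC1=O
F3 | step 7 | (±)-4-hydroxy-4-[(E)-prop-1-enyl]-3-[3-(benzoyloxy)prop-1-en-2-yl]cyclobut-2-en-1-one | C/C=C/C1(O)C(C(=C)COC(=O)c2ccccc2)=CC1=O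
F4 | step 7 | 2-(2,5-dihydroxy-4-methylphenyl)prop-2-en-1-yl benzoate | C=C(COC(=O)c1ccccc1)c1cc(O)c(C)cc1O
F5 | step 7 | 2-[2-hydroxy-4-methyl-5-(triisopropylsilyloxy)phenyl]prop-2-en-1-yl benzoate | C=C(COC(=O)c1ccccc1)c1cc(O[Si](C(C)C)(C(C)C)C(C)C)c(C)cc1O
F6 | step 7 | 2-[2-(isobutyryloxy)-4-methyl-5-(triisopropylsilyloxy)phenyl]prop-2-en-1-yl benzoate | C=C(COC(=O)c1ccccc1)c1cc(O[Si](C(C)C)(C(C)C)C(C)C)c(C)cc1OC(=O)C(C)C
F7 | step 4 | 3-isopropoxycyclobut-3-ene-1,2-dione | CC(C)OC1=CC(=O)C1=O
F8 | step 4 | (±)-4-hydroxy-3-isopropoxy-4-[(E)-prop-1-enyl]cyclobut-2-en-1-one | C/C=C/C1(O)C(OC(C)C)=CC1=O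
F9 | step 3 | (±)-4-hydroxy-2,3-diisopropoxycyclobut-2-en-1-one | CC(C)OC1=C(OC(C)C)C(O)C1=O
F10 | step 3 | (±)-2,3-diisopropoxy-4-(trimethylsilyloxy)cyclobut-2-en-1-one | CC(C)OC1=C(OC(C)C)C(O[Si](C)(C)C)C1=O
F11 | step 5 | 3-(3-hydroxyprop-1-en-2-yl)cyclobut-3-ene-1,2-dione | C=C(CO)C1=CC(=O)C1=O
F12 | step 5 | 2-(3,4-dioxocyclobut-1-en-1-yl)prop-2-en-1-yl benzoate | C=C(COC(=O)c1ccccc1)C1=CC(=O)C1=O
A1 | alternative 1 | 2-[5-(tert-butyldimethylsilyloxy)-2-(isobutyryloxy)-4-methylphenyl]prop-2-en-1-yl benzoate | C=C(COC(=O)c1ccccc1)c1cc(O[Si](C)(C)C(C)(C)C)c(C)cc1OC(=O)C(C)C
A2 | alternative 1 | 4-(tert-butyldimethylsilyloxy)-2-iodo-5-methylphenyl 2-methylpropanoate | Ic1cc(O[Si](C)(C)C(C)(C)C)c(C)cc1OC(=O)C(C)C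
A3 | alternative 1 | propadiene | C=C=C
A4 | alternative 1 | cesium benzoate | [Cs+].[O-]C(=O)c1ccccc1
A5 | alternative 1 | 2-methylbenzene-1,4-diol | Cc1cc(O)ccc1O
A6 | alternative 2 | 2-[2-hydroxy-5-(4-methoxybenzyloxy)-4-methylphenyl]prop-2-en-1-yl benzoate | C=C(COC(=O)c1ccccc1)c1cc(OCc2ccc(OC)cc2)c(C)cc1O
A7 | alternative 2 | pentacarbonyl[(4-methoxybenzyloxy)(prop-1-en-2-yl)methylidene]chromium | COc1ccc(COC(C(C)=C)=[Cr](=C=O)(=C=O)(=C=O)(=C=O)=C=O)cc1
A8 | alternative 2 | 2-methylidenebut-3-yn-1-yl benzoate | C#CC(=C)COC(=O)c1ccccc1
A9 | alternative 3 | 2-[2-(benzoyloxy)acetyl]-4-hydroxy-5-methylphenyl 2-methylpropanoate | O=C(COC(=O)c1ccccc1)c1cc(O)c(C)cc1OC(=O)C(C)C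
A10 | alternative 3 | 4-methylfuran-2-yl 2-methylpropanoate | CC(C)C(=O)Oc1cc(C)co1
A11 | alternative 3 | 2-oxobut-3-yn-1-yl benzoate | C#CC(=O)COC(=O)c1ccccc1
A12 | alternative 3 | (±)-2-[2-(benzoyloxy)acetyl]-5-methyl-7-oxabicyclo[2.2.1]hepta-2,5-dien-1-yl 2-methylpropanoate | CC1=CC2(OC(=O)C(C)C)OC1C=C2C(=O)COC(=O)c1ccccc1
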